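**Assumption:** the SMILES is read as the (2R,3S) series; 3,4,5-tris(benzyloxy)benzoic acid and 3,4,5-tris(benzyloxy)benzaldehyde are bought.

## Retrosynthetic overview

1. Target ⇒ hexa-O-benzyl, diphenylmethylene-protected 3,7-bis-ester, by one global hydrogenolysis.
2. 7-O–C(=O) bond ⇒ 5,7-diol 3-O-ester + 3,4,5-tris(benzyloxy)benzaldehyde, joined by a site-selective anodic carbene-catalysed oxidative aroylation (key step).
3. 3-O–C(=O) bond ⇒ Steglich esterification on the catechol ketal, with both ring A phenols masked in the flask as silyl ethers.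
4. Catechol ketal ⇒ (+)-catechin, which brings rings A, B and C and both stereocentres; the only ring formed is the benzodioxole protecting ring on ring B, and no stereocentre is made or touched.

## Route

Step 1
Reactants: 1 (+)-catechin; 2 dichlorodiphenylmethane
Product: 3 3',4'-O-diphenylmethylene-(+)-catechin
Conditions: Ph2CCl2 (1.3 equiv), K2CO3 (2.5 equiv), MeCN, rt, N2, 24 h
Reagents that add atoms: dichlorodiphenylmethane (compound 2), ClC(Cl)(c1ccccc1)c1ccccc1
Why: Catechol acetalisation with a gem-dichloride (diphenylmethylene ketal formation): only the ortho-dihydroxy unit of ring B can close the five-membered 2,2-diphenyl-1,3-benzodioxole, the meta-related ring A phenols and 3-OH cannot, and mild base at room temperature leaves C-2 and C-3 (both bought with catechin) untouched.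

Step 2
Reactants: 3 3',4'-O-diphenylmethylene-(+)-catechin; 4 3,4,5-tris(benzyloxy)benzoic acid
Product: 7 3',4'-O-diphenylmethylene-(+)-catechin 3-O-[3,4,5-tris(benzyloxy)benzoate] (5,7-diol), via bis-TBS ether 5 (not isolated), via bis-TBS 3-O-ester 6 (not isolated)
Conditions: TBSCl (2.2 equiv), Et3N, DMAP (cat.), CH2Cl2/THF, 0 °C to rt; then 4, DCC, DMAP, rt; then MeOH quench, Bu4NF/AcOH, THF, 0 °C
Reagents that add atoms: 3,4,5-tris(benzyloxy)benzoic acid (compound 4), OC(=O)c1cc(OCc2ccccc2)c(OCc2ccccc2)c(OCc2ccccc2)c1; tert-butyldimethylsilyl chloride, CC(C)(C)[Si](C)(C)Cl (its atoms are present only in 5 and 6)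
Why: Chemoselective phenol silylation (TBSCl/Et3N does not silylate the hindered secondary 3-OH), then Steglich esterification of the only free hydroxyl with retention at C-3 (the carbinol C–O bond is never broken), then fluoride cleavage of the aryl silyl ethers, which are far more labile than the alkyl benzoate; no stereocentre is formed.

Step 3
Reactants: 7 3',4'-O-diphenylmethylene-(+)-catechin 3-O-[3,4,5-tris(benzyloxy)benzoate]; 8 3,4,5-tris(benzyloxy)benzaldehyde
Product: 11 3',4'-O-diphenylmethylene-protected 3,7-bis-O-[3,4,5-tris(benzyloxy)benzoate], via Breslow intermediate 9 (not isolated), via acyl triazolium 10 (not isolated)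
Conditions: 8 (1.05 equiv), 2-mesityl-6,7-dihydro-5H-pyrrolo[2,1-c][1,2,4]triazol-2-ium tetrafluoroborate (15 mol%), DBU (0.5 equiv), n-Bu4NBF4 (0.1 M), THF/MeCN, 4 Å MS, undivided cell, graphite anode, platinum cathode, controlled anode potential (about −0.7 V vs Fc+/Fc, set by CV), 2.1 F/mol, 0 °C to rt, N2
Reagents that add atoms: 3,4,5-tris(benzyloxy)benzaldehyde (compound 8), O=Cc1cc(OCc2ccccc2)c(OCc2ccccc2)c(OCc2ccccc2)c1; the triazolium salt, Cc1cc(C)c(c(C)c1)-[n+]1cn2CCCc2n1.F[B-](F)(F)F (its atoms are present only in 9 and 10)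
Why: Proposed new method: the carbene adds to aldehyde 8 to give Breslow intermediate 9, which is oxidised at the anode by two electrons, at a potential far below that needed for the phenols, the benzyl ethers or the benzodioxole, to the bulky N-mesityl acyl triazolium 10; because 10 is metered in by the charge passed and stays at low concentration, it is expected to aroylate the unflanked 7-OH in preference to the 5-OH, which is hemmed in by the C-4 methylene and the 3-O-aroyl group, while DBU-H+ is reduced to H2 at the cathode and any 5-O-aryl ester can in principle return to the acyl azolium pool by carbene-catalysed transesterification; no stereocentre is formed, and the closest known reaction type is the anodic NHC-catalysed oxidative esterification of aldehydes with simple alcohols (oxidation of Breslow intermediates), which has not been shown for site-selective mono-aroylation of an unprotected polyphenol.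

Step 4
Reactants: 11 3',4'-O-diphenylmethylene-protected 3,7-bis-O-[3,4,5-tris(benzyloxy)benzoate]
Product: 12 target
Conditions: H2 (1 atm), Pd(OH)2 on carbon (20 wt%), THF/EtOAc, rt, then filtration and Sephadex LH-20
Reagents that add atoms: none
Why: Heterogeneous catalytic hydrogenolysis cleaves the six benzyl ethers to toluene and the diphenylmethylene ketal to diphenylmethane under neutral conditions that leave both gallate esters (including the phenolic 7-O-ester), the flavan C-2–O bond and the two stereocentres unchanged.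

## Compound list

1 | (+)-catechin, (2R,3S)-2-(3,4-dihydroxyphenyl)chromane-3,5,7-triol | Oc1cc(O)c2c(c1)O[C@H](c1ccc(O)c(O)c1)[C@@H](O)C2 | starting material
2 | dichlorodiphenylmethane | ClC(Cl)(c1ccccc1)c1ccccc1 | starting material
3 | (2R,3S)-2-(2,2-diphenyl-1,3-benzodioxol-5-yl)chromane-3,5,7-triol (3',4'-O-diphenylmethylene-(+)-catechin) | Oc1cc(O)c2c(c1)O[C@H](c1ccc3OC(c4ccccc4)(c4ccccc4)Oc3c1)[C@@H](O)C2 | intermediate
4 | 3,4,5-tris(benzyloxy)benzoic acid | OC(=O)c1cc(OCc2ccccc2)c(OCc2ccccc2)c(OCc2ccccc2)c1 | starting material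
5 | (2R,3S)-5,7-bis(tert-butyldimethylsilyloxy)-2-(2,2-diphenyl-1,3-benzodioxol-5-yl)chroman-3-ol | CC(C)(C)[Si](C)(C)Oc1cc(O[Si](C)(C)C(C)(C)C)c2c(c1)O[C@H](c1ccc3OC(c4ccccc4)(c4ccccc4)Oc3c1)[C@@H](O)C2 | intermediate
6 | (2R,3S)-5,7-bis(tert-butyldimethylsilyloxy)-2-(2,2-diphenyl-1,3-benzodioxol-5-yl)chroman-3-yl 3,4,5-tris(benzyloxy)benzoate | CC(C)(C)[Si](C)(C)Oc1cc(O[Si](C)(C)C(C)(C)C)c2c(c1)O[C@H](c1ccc3OC(c4ccccc4)(c4ccccc4)Oc3c1)[C@@H](OC(=O)c1cc(OCc3ccccc3)c(OCc3ccccc3)c(OCc3ccccc3)c1)C2 | intermediate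
7 | (2R,3S)-2-(2,2-diphenyl-1,3-benzodioxol-5-yl)-5,7-dihydroxychroman-3-yl 3,4,5-tris(benzyloxy)benzoate | Oc1cc(O)c2c(c1)O[C@H](c1ccc3OC(c4ccccc4)(c4ccccc4)Oc3c1)[C@@H](OC(=O)c1cc(OCc3ccccc3)c(OCc3ccccc3)c(OCc3ccccc3)c1)C2 | intermediate
8 | 3,4,5-tris(benzyloxy)benzaldehyde | O=Cc1cc(OCc2ccccc2)c(OCc2ccccc2)c(OCc2ccccc2)c1 | starting material
9 | Breslow intermediate: [2-mesityl-6,7-dihydro-2H,5H-pyrrolo[2,1-c][1,2,4]triazol-3-ylidene][3,4,5-tris(benzyloxy)phenyl]methanol | OC(c1cc(OCc2ccccc2)c(OCc2ccccc2)c(OCc2ccccc2)c1)=C1N(c2c(C)cc(C)cc2C)N=C2CCCN12 | intermediate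
10 | acyl triazolium: 2-mesityl-3-[3,4,5-tris(benzyloxy)benzoyl]-6,7-dihydro-5H-pyrrolo[2,1-c][1,2,4]triazol-2-ium tetrafluoroborate | O=C(c1cc(OCc2ccccc2)c(OCc2ccccc2)c(OCc2ccccc2)c1)c1n2CCCc2n[n+]1-c1c(C)cc(C)cc1C.F[B-](F)(F)F | intermediate
11 | (2R,3S)-2-(2,2-diphenyl-1,3-benzodioxol-5-yl)-5-hydroxy-3-{[3,4,5-tris(benzyloxy)benzoyl]oxy}chroman-7-yl 3,4,5-tris(benzyloxy)benzoate | O=C(Oc1cc(O)c2c(c1)O[C@H](c1ccc3OC(c4ccccc4)(c4ccccc4)Oc3c1)[C@@H](OC(=O)c1cc(OCc3ccccc3)c(OCc3ccccc3)c(OCc3ccccc3)c1)C2)c1cc(OCc2ccccc2)c(OCc2ccccc2)c(OCc2ccccc2)c1 | intermediate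
12 | (2R,3S)-2-(3,4-dihydroxyphenyl)-5-hydroxy-3-[(3,4,5-trihydroxybenzoyl)oxy]chroman-7-yl 3,4,5-trihydroxybenzoate | O=C(Oc1cc(O)c2c(c1)O[C@H](c1ccc(O)c(O)c1)[C@@H](OC(=O)c1cc(O)c(O)c(O)c1)C2)c1cc(O)c(O)c(O)c1 | target

## Step count and risks

Total step count: 4. Longest linear sequence: 4 steps from (+)-catechin 1.

The three steps most likely to fail are steps 3, 2 and 4.

**Step 3 (the new anodic site-selective aroylation).** The risks are insufficient 7-O over 5-O selectivity, over-aroylation to the 5,7-diester, and slow Breslow formation from the electron-rich aldehyde. The fallback uses only known chemistry and fixes the regiochemistry with protecting groups; it sets out from 7 and comes back to the route at 12. Diol 7 is silylated with the bulky TBDPSCl (1.05 equiv, imidazole, DMF, −20 °C) at the unflanked 7-OH to give the 7-O-TBDPS ether F1. The regiochemistry is checked by NOE between the remaining 5-OH and H-4, and any wrong isomer is recycled with fluoride. Mitsunobu etherification (BnOH, PPh3, DIAD, THF) then benzylates the 5-OH under neutral conditions to give the 5-O-benzyl 7-O-TBDPS ether F2. Bu4NF/AcOH frees the 7-OH to give the 5-O-benzyl 7-phenol F3. Steglich esterification with acid 4 (DCC, DMAP, CH2Cl2) gives the 5-O-benzyl 3,7-bis-ester F4. Hydrogenolysis under the step 4 conditions removes seven benzyl groups and the ketal and delivers 12.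

**Step 2 (three-stage one-pot).** The risks are incomplete discrimination between the phenols and 3-OH in the silylation, and acylation of freed phenols by left-over activated acid during the fluoride stage. The fallback drops the silyl masking; it sets out from 3 and comes back at 7. Triol 3 is acylated exhaustively with acid 4 (3.5 equiv, DCC, DMAP, CH2Cl2) to give the 3,5,7-tri-O-ester F5. The two phenolic esters are then removed selectively by aminolysis with pyrrolidine (CH2Cl2, rt), which leaves the alkyl 3-O-ester and gives 7.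

**Step 4 (global hydrogenolysis).** The risks are sluggish cleavage of the diphenylmethylene ketal, catalyst poisoning, and loss of the phenolic 7-O-ester on prolonged reaction. The fallback removes the ketal by hydrolysis instead; it sets out from 11 and comes back at 12. Ketal 11 is hydrolysed with AcOH/H2O (4:1, 80 °C) to give the hexa-O-benzyl catechol F6. The six benzyl ethers alone are then hydrogenolysed (H2, Pd(OH)2 on carbon, THF/EtOAc, rt) to give 12.

## Further compounds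

F1 | step 3 | (2R,3S)-7-(tert-butyldiphenylsilyloxy)-2-(2,2-diphenyl-1,3-benzodioxol-5-yl)-5-hydroxychroman-3-yl 3,4,5-tris(benzyloxy)benzoate | CC(C)(C)[Si](c1ccccc1)(c1ccccc1)Oc1cc(O)c2c(c1)O[C@H](c1ccc3OC(c4ccccc4)(c4ccccc4)Oc3c1)[C@@H](OC(=O)c1cc(OCc3ccccc3)c(OCc3ccccc3)c(OCc3ccccc3)c1)C2
F2 | step 3 | (2R,3S)-5-(benzyloxy)-7-(tert-butyldiphenylsilyloxy)-2-(2,2-diphenyl-1,3-benzodioxol-5-yl)chroman-3-yl 3,4,5-tris(benzyloxy)benzoate | CC(C)(C)[Si](c1ccccc1)(c1ccccc1)Oc1cc(OCc3ccccc3)c2c(c1)O[C@H](c1ccc3OC(c4ccccc4)(c4ccccc4)Oc3c1)[C@@H](OC(=O)c1cc(OCc3ccccc3)c(OCc3ccccc3)c(OCc3ccccc3)c1)C2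
F3 | step 3 | (2R,3S)-5-(benzyloxy)-2-(2,2-diphenyl-1,3-benzodioxol-5-yl)-7-hydroxychroman-3-yl 3,4,5-tris(benzyloxy)benzoate | Oc1cc(OCc3ccccc3)c2c(c1)O[C@H](c1ccc3OC(c4ccccc4)(c4ccccc4)Oc3c1)[C@@H](OC(=O)c1cc(OCc3ccccc3)c(OCc3ccccc3)c(OCc3ccccc3)c1)C2
F4 | step 3 | (2R,3S)-5-(benzyloxy)-2-(2,2-diphenyl-1,3-benzodioxol-5-yl)-3-{[3,4,5-tris(benzyloxy)benzoyl]oxy}chroman-7-yl 3,4,5-tris(benzyloxy)benzoate | O=C(Oc1cc(OCc3ccccc3)c2c(c1)O[C@H](c1ccc3OC(c4ccccc4)(c4ccccc4)Oc3c1)[C@@H](OC(=O)c1cc(OCc3ccccc3)c(OCc3ccccc3)c(OCc3ccccc3)c1)C2)c1cc(OCc2ccccc2)c(OCc2ccccc2)c(OCc2ccccc2)c1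
F5 | step 2 | (2R,3S)-2-(2,2-diphenyl-1,3-benzodioxol-5-yl)chromane-3,5,7-triyl tris[3,4,5-tris(benzyloxy)benzoate] | O=C(Oc1cc(OC(=O)c3cc(OCc4ccccc4)c(OCc4ccccc4)c(OCc4ccccc4)c3)c2c(c1)O[C@H](c1ccc3OC(c4ccccc4)(c4ccccc4)Oc3c1)[C@@H](OC(=O)c1cc(OCc3ccccc3)c(OCc3ccccc3)c(OCc3ccccc3)c1)C2)c1cc(OCc2ccccc2)c(OCc2ccccc2)c(OCc2ccccc2)c1
F6 | step 4 | (2R,3S)-2-(3,4-dihydroxyphenyl)-5-hydroxy-3-{[3,4,5-tris(benzyloxy)benzoyl]oxy}chroman-7-yl 3,4,5-tris(benzyloxy)benzoate | O=C(Oc1cc(O)c2c(c1)O[C@H](c1ccc(O)c(O)c1)[C@@H](OC(=O)c1cc(OCc3ccccc3)c(OCc3ccccc3)c(OCc3ccccc3)c1)C2)c1cc(OCc2ccccc2)c(OCc2ccccc2)c(OCc2ccccc2)c1
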